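**Assumption:** the target is 19‑O‑descarbamoyl‑(+)‑discodermolide. Discodermolide numbering is used (C1 = lactone C=O, C24 = terminal CH2). TBS = tert‑butyldimethylsilyl, Cb = C(O)N(iPr)2.

## Retrosynthetic overview
1. Global desilylation, then an sp2–sp3 Suzuki disconnection at C14–C15 gives a C1–C14 (Z)‑vinyl iodide and a C15–C24 alkyl iodide.
2. The C1–C14 piece comes from a Zhao–Wittig at C13, a C5–C6 boron aldol and a 1,3‑anti reduction at C7. The only ring (the δ‑lactone) closes late, by oxidative lactonisation of the C1/C5 diol.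
3. The C15–C24 piece comes from an Evans syn aldol (C16–C17) and a Ni‑Kumada vinylation of a (Z)‑enol carbamate, which gives the Z‑diene.
4. The C1–C5 aldehyde, the C6–C13 Z‑enone and the C17–C24 diene all derive from one common (Z)‑enol carbamate stereotriad.
5. Key bond (C3–C4 = C10–C11 = C19–C20): a titanated crotyl carbamate (d3 homoenolate) adds to the (S)‑Roche aldehyde.

## Route

**Step 1**
Reactants: 1 (E)-but-2-en-1-ol
Product: 2 (E)-but-2-en-1-yl N,N-diisopropylcarbamate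
Conditions: NaH, iPr2NCOCl, THF, 0 °C → reflux
Reagents that add atoms: N,N-diisopropylcarbamoyl chloride, CC(C)N(C(C)C)C(Cl)=O
Why: O‑carbamoylation of the alkoxide; no stereocentre is formed and the E‑alkene is untouched.

**Step 2**
Reactants: 3 methyl (S)-3-hydroxy-2-methylpropanoate
Product: 4 methyl (S)-3-(TBS-oxy)-2-methylpropanoate
Conditions: TBSCl, imidazole, CH2Cl2, rt
Reagents that add atoms: TBSCl, CC(C)(C)[Si](C)(C)Cl
Why: standard silylation of a primary alcohol; the stereocentre comes from the chiral pool.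

**Step 3**
Reactants: 4 methyl (S)-3-(TBS-oxy)-2-methylpropanoate
Product: 5 (S)-3-(TBS-oxy)-2-methylpropanal
Conditions: DIBAL-H (1.05 equiv), CH2Cl2, −78 °C; Rochelle salt
Reagents that add atoms: none
Why: partial ester reduction through the stable tetrahedral aluminate at −78 °C; the α‑centre is kept when the aldehyde is used cold and crude.

**Step 4 (key step)**
Reactants: 2 (E)-but-2-en-1-yl N,N-diisopropylcarbamate; 5 (S)-3-(TBS-oxy)-2-methylpropanal
Product: 8 (1Z,3S,4S,5S)-6-(TBS-oxy)-4-hydroxy-3,5-dimethylhex-1-en-1-yl N,N-diisopropylcarbamate, via (S)-lithiocrotyl carbamate sparteine complex 6 (not isolated), via (R)-triisopropoxytitanium crotyl carbamate 7 (not isolated)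
Conditions: n-BuLi, (−)-sparteine, pentane/cyclohexane, −70 °C (crystallisation); Ti(OiPr)4, −70 °C; then 5, −70 °C; aq. work-up
Reagents that add atoms: none
Why: Hoppe asymmetric homoaldol, in which the crotyl carbamate acts as a homoenolate whose γ‑carbon (normally the electrophilic β‑carbon of an enal) attacks the aldehyde carbon; the (S)‑Li·sparteine complex enriched by crystallisation is titanated with inversion, and the (R)‑Ti reagent reacts through a closed chair (aldehyde R equatorial, OCb axial) to set the anti OH/Me pair and the Z‑enol carbamate under reagent control, matched with Felkin attack (OH syn to the Roche methyl).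

**Step 5**
Reactants: 8 homoaldol adduct
Product: 9 (1Z,3S,4S,5S)-4,6-bis(TBS-oxy)-3,5-dimethylhex-1-en-1-yl N,N-diisopropylcarbamate (common precursor)
Conditions: TBSOTf, 2,6-lutidine, CH2Cl2, −78 → 0 °C
Reagents that add atoms: TBSOTf, CC(C)(C)[Si](C)(C)OS(=O)(=O)C(F)(F)F
Why: silyl triflate silylation of a hindered secondary alcohol; the buffered medium leaves the enol carbamate intact.

**Step 6**
Reactants: 9 common precursor
Product: 10 (2R,3R,4S)-3,5-bis(TBS-oxy)-2,4-dimethylpentanal (C1–C5)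
Conditions: O3, CH2Cl2, −78 °C; PPh3, −78 °C → rt
Reagents that add atoms: ozone, [O-][O+]=O
Why: ozonolysis of the electron‑rich enol carbamate C=C unmasks the homoaldol adduct as an anti‑aldol product; the neutral reductive work-up keeps the α‑centre (C4).

**Step 7**
Reactants: 9 common precursor
Product: 12 (5S,6S,7S)-6,8-bis(TBS-oxy)-5,7-dimethyloct-3-yn-2-one (C6–C13), via lithium acetylide 11 (not isolated)
Conditions: t-BuLi (2.2 equiv), THF, −78 → −20 °C; then MeC(O)N(OMe)Me, −78 → 0 °C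
Reagents that add atoms: N-methoxy-N-methylacetamide, CC(=O)N(C)OC
Why: α‑lithiation of the alkenyl carbamate with loss of LiOCb (Fritsch–Buttenberg–Wiechell‑type elimination) gives the acetylide, which undergoes Weinreb ketone synthesis in the same flask; C10 is not acidified and is retained.

**Step 8**
Reactants: 12 ynone
Product: 13 (3Z,5S,6S,7S)-6,8-bis(TBS-oxy)-5,7-dimethyloct-3-en-2-one
Conditions: H2 (1 atm), Lindlar catalyst, quinoline, hexane/EtOAc, rt, stopped at 1 equiv H2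
Reagents that add atoms: none
Why: Lindlar syn semihydrogenation gives the Z‑enone (C8=C9); no other reducible π‑bond is present at this stage.

**Step 9**
Reactants: 13 Z-enone; 10 C1–C5 aldehyde
Product: 15 C1–C13 aldol adduct (5S)-5-hydroxy-7-oxo-(8Z)-ene with 1,3,11,13-tetrakis(TBS-oxy), via dicyclohexylboron dienolate 14 (not isolated)
Conditions: c-Hex2BCl, Et3N, Et2O, 0 °C; 10, −78 → −20 °C; H2O2, MeOH, pH 7 buffer, 0 °C
Reagents that add atoms: none
Why: Paterson boron aldol of a methyl ketone through a cyclic transition state; the A(1,3)‑locked γ‑stereocentre (C10) of the Z‑dienolate exerts 1,6‑induction, which overrides the Felkin bias of 10 and gives the 4,5‑anti (5S) carbinol.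

**Step 10**
Reactants: 15 aldol adduct
Product: 16 (5S,7S)-5,7-diol (C1–C13, four TBS ethers)
Conditions: Me4NBH(OAc)3, MeCN/AcOH, −30 °C
Reagents that add atoms: none
Why: Evans–Saksena reduction, in which hydride is delivered intramolecularly from the C5‑O‑bound acetoxyborohydride through a chair, giving the 1,3‑anti diol (7S) by clean 1,2‑reduction of the enone.

**Step 11**
Reactants: 16 diol
Product: 17 C1,C5,C7,C13-tetraol with 3,11-bis(TBS-oxy)
Conditions: HF·pyridine, pyridine, THF, 0 °C → rt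
Reagents that add atoms: none
Why: kinetically selective desilylation; the two primary TBS ethers cleave much faster than the two flanked secondary ones.

**Step 12**
Reactants: 17 tetraol
Product: 19 C1–C13 δ-lactone aldehyde (C13 CHO, free 7-OH, 3,11-bis(TBS-oxy)), via C1 lactol 18 (not isolated)
Conditions: TEMPO (20 mol %), PhI(OAc)2 (3.5 equiv), CH2Cl2, rt
Reagents that add atoms: none
Why: TEMPO/BAIB oxidation is selective for primary alcohols; the C1 aldehyde is trapped by 5‑OH as a six‑ring lactol and oxidised on to the lactone (oxidative lactonisation), while C13‑OH, which has no partner hydroxyl, stops at the aldehyde, so the two identical chain ends are differentiated and the only ring is closed.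

**Step 13**
Reactants: 19 lactone aldehyde
Product: 20 C1–C14 (13Z)-14-iodo alkene (vinyl iodide)
Conditions: EtPPh3I, n-BuLi, THF, rt; I2, −78 °C; NaHMDS, −20 °C; then 19 (ylide 3–4 equiv), −78 → −30 °C
Reagents that add atoms: ethyltriphenylphosphonium iodide, CC[P+](c1ccccc1)(c1ccccc1)c1ccccc1.[I-]; iodine, II
Why: Zhao (Stork–Zhao type) Wittig olefination; the non‑stabilised α‑iodoethylidene ylide gives the (Z)‑2‑iodoalkene kinetically, excess ylide covers the free 7‑OH, and the aldehyde reacts far faster than the lactone at low temperature.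

**Step 14**
Reactants: 9 common precursor
Product: 21 (3Z,5S,6S,7S)-6,8-bis(TBS-oxy)-5,7-dimethylocta-1,3-diene (C17–C24)
Conditions: CH2=CHMgBr (3 equiv), Ni(acac)2 (10 mol %), Et2O/THF, 0 °C → rt
Reagents that add atoms: vinylmagnesium bromide, C=C[Mg]Br
Why: Ni‑catalysed Kumada‑type C–O cross‑coupling of the alkenyl carbamate proceeds with retention, so the Z geometry from step 4 becomes the terminal Z‑diene.

**Step 15**
Reactants: 21 diene
Product: 22 C17 primary alcohol (19-OTBS)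
Conditions: HF·pyridine, pyridine, THF, 0 °C
Reagents that add atoms: none
Why: selective cleavage of the primary TBS ether over the hindered secondary one.

**Step 16**
Reactants: 22 alcohol
Product: 23 C17 aldehyde (C17–C24)
Conditions: Dess–Martin periodinane, NaHCO3, CH2Cl2, 0 °C → rt
Reagents that add atoms: none
Why: neutral Dess–Martin oxidation, without epimerisation at C18 or isomerisation of the diene.

**Step 17**
Reactants: 23 aldehyde; 24 (R)-4-benzyl-3-propionyloxazolidin-2-one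
Product: 26 C15–C24 syn-aldol imide (17-OH, 16-Me), via Z-boron enolate 25 (not isolated)
Conditions: n-Bu2BOTf, Et3N, CH2Cl2, −78 → 0 °C; 23, −78 → 0 °C; H2O2, MeOH, pH 7 buffer
Reagents that add atoms: none
Why: Evans syn aldol; the Z(O)‑boron enolate reacts through a Zimmerman–Traxler chair, and the (R)‑auxiliary dictates the 16,17‑syn pair with the absolute sense needed (17‑OH syn to 18‑Me), overriding the aldehyde bias.

**Step 18**
Reactants: 26 aldol imide
Product: 27 17,19-bis(TBS-oxy) imide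
Conditions: TBSOTf, 2,6-lutidine, CH2Cl2, 0 °C
Reagents that add atoms: TBSOTf, CC(C)(C)[Si](C)(C)OS(=O)(=O)C(F)(F)F
Why: silyl triflate silylation, which also blocks retro‑aldol in the next step.

**Step 19**
Reactants: 27 imide
Product: 28 C15 primary alcohol
Conditions: LiBH4, EtOH (1 equiv), THF, 0 °C
Reagents that add atoms: none
Why: reductive removal of the Evans auxiliary at the exocyclic carbonyl, without epimerisation at C16.

**Step 20**
Reactants: 28 alcohol
Product: 29 C15–C24 primary iodide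
Conditions: PPh3, imidazole, I2, benzene/Et2O, 0 °C → rt
Reagents that add atoms: iodine, II
Why: Appel‑type iodination (SN2 at the primary carbon); I2 is complexed to PPh3 first, so the diene is not attacked.

**Step 21**
Reactants: 29 alkyl iodide; 20 vinyl iodide
Product: 32 tetra-TBS descarbamoyl-discodermolide (free 7-OH), via primary alkyllithium 30 (not isolated), via lithium B-alkyl borinate 31 (not isolated)
Conditions: 29, t-BuLi (2.1 equiv), Et2O, −78 °C; 9-MeO-9-BBN, THF, −78 °C → rt; then 20, Pd(dppf)Cl2 (10 mol %), AsPh3, aq. K3PO4, DMF, rt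
Reagents that add atoms: none
Why: B‑alkyl Suzuki–Miyaura coupling (Marshall–Johnson variant); oxidative addition and reductive elimination retain the Z geometry, and the free OH and the lactone of 20 tolerate the mild base.

**Step 22**
Reactants: 32 protected compound
Product: 33 target CNP0103248.1
Conditions: HF·pyridine, THF, rt
Reagents that add atoms: none
Why: global fluoride desilylation of the four secondary TBS ethers; any lactone opened in step 21 re‑closes in the acidic medium, and no stereocentre is touched.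

## Compound list
1 | (E)-but-2-en-1-ol | C/C=C/CO | starting material
2 | (E)-but-2-en-1-yl N,N-diisopropylcarbamate | C/C=C/COC(=O)N(C(C)C)C(C)C | intermediate
3 | methyl (S)-3-hydroxy-2-methylpropanoate | COC(=O)[C@@H](C)CO | starting material
4 | methyl (S)-3-(TBS-oxy)-2-methylpropanoate | COC(=O)[C@@H](C)CO[Si](C)(C)C(C)(C)C | intermediate
5 | (S)-3-(TBS-oxy)-2-methylpropanal | O=C[C@@H](C)CO[Si](C)(C)C(C)(C)C | intermediate
6 | (S)-1-lithio-(E)-but-2-enyl carbamate (sparteine ligand omitted) | C/C=C/[C@H]([Li])OC(=O)N(C(C)C)C(C)C | intermediate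
7 | (R)-1-(triisopropoxytitanio)-(E)-but-2-enyl carbamate | C/C=C/[C@@H]([Ti](OC(C)C)(OC(C)C)OC(C)C)OC(=O)N(C(C)C)C(C)C | intermediate
8 | (1Z,3S,4S,5S) homoaldol adduct | CC(C)N(C(C)C)C(=O)O/C=C\[C@H](C)[C@H](O)[C@@H](C)CO[Si](C)(C)C(C)(C)C | intermediate
9 | bis-TBS common precursor | CC(C)N(C(C)C)C(=O)O/C=C\[C@H](C)[C@H](O[Si](C)(C)C(C)(C)C)[C@@H](C)CO[Si](C)(C)C(C)(C)C | intermediate
10 | (2R,3R,4S)-3,5-bis(TBS-oxy)-2,4-dimethylpentanal | O=C[C@H](C)[C@H](O[Si](C)(C)C(C)(C)C)[C@@H](C)CO[Si](C)(C)C(C)(C)C | intermediate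
11 | lithium acetylide of (3S,4S,5S)-4,6-bis(TBS-oxy)-3,5-dimethylhex-1-yne | [Li]C#C[C@H](C)[C@H](O[Si](C)(C)C(C)(C)C)[C@@H](C)CO[Si](C)(C)C(C)(C)C | intermediate
12 | (5S,6S,7S) methyl ynone | CC(=O)C#C[C@H](C)[C@H](O[Si](C)(C)C(C)(C)C)[C@@H](C)CO[Si](C)(C)C(C)(C)C | intermediate
13 | (3Z,5S,6S,7S) methyl Z-enone | CC(=O)/C=C\[C@H](C)[C@H](O[Si](C)(C)C(C)(C)C)[C@@H](C)CO[Si](C)(C)C(C)(C)C | intermediate
14 | dicyclohexylboron dienolate of 13 | C=C(OB(C1CCCCC1)C1CCCCC1)/C=C\[C@H](C)[C@H](O[Si](C)(C)C(C)(C)C)[C@@H](C)CO[Si](C)(C)C(C)(C)C | intermediate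
15 | C1–C13 β-hydroxy Z-enone | CC(C)(C)[Si](C)(C)OC[C@H](C)[C@@H](O[Si](C)(C)C(C)(C)C)[C@@H](C)/C=C\C(=O)C[C@H](O)[C@H](C)[C@H](O[Si](C)(C)C(C)(C)C)[C@@H](C)CO[Si](C)(C)C(C)(C)C | intermediate
16 | C1–C13 5,7-anti diol | CC(C)(C)[Si](C)(C)OC[C@H](C)[C@@H](O[Si](C)(C)C(C)(C)C)[C@@H](C)/C=C\[C@@H](O)C[C@H](O)[C@H](C)[C@H](O[Si](C)(C)C(C)(C)C)[C@@H](C)CO[Si](C)(C)C(C)(C)C | intermediate
17 | C1–C13 tetraol | OC[C@H](C)[C@@H](O[Si](C)(C)C(C)(C)C)[C@@H](C)/C=C\[C@@H](O)C[C@H](O)[C@H](C)[C@H](O[Si](C)(C)C(C)(C)C)[C@@H](C)CO | intermediate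
18 | C1 lactol C13 aldehyde (anomers) | O=C[C@H](C)[C@@H](O[Si](C)(C)C(C)(C)C)[C@@H](C)/C=C\[C@@H](O)C[C@@H]1OC(O)[C@H](C)[C@@H](O[Si](C)(C)C(C)(C)C)[C@H]1C | intermediate
19 | δ-lactone C13 aldehyde | O=C[C@H](C)[C@@H](O[Si](C)(C)C(C)(C)C)[C@@H](C)/C=C\[C@@H](O)C[C@@H]1OC(=O)[C@H](C)[C@@H](O[Si](C)(C)C(C)(C)C)[C@H]1C | intermediate
20 | C1–C14 (Z)-vinyl iodide | I/C(C)=C\[C@H](C)[C@@H](O[Si](C)(C)C(C)(C)C)[C@@H](C)/C=C\[C@@H](O)C[C@@H]1OC(=O)[C@H](C)[C@@H](O[Si](C)(C)C(C)(C)C)[C@H]1C | intermediate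
21 | C17–C24 Z-diene bis-TBS ether | C=C/C=C\[C@H](C)[C@H](O[Si](C)(C)C(C)(C)C)[C@@H](C)CO[Si](C)(C)C(C)(C)C | intermediate
22 | C17 alcohol | C=C/C=C\[C@H](C)[C@H](O[Si](C)(C)C(C)(C)C)[C@@H](C)CO | intermediate
23 | C17 aldehyde | C=C/C=C\[C@H](C)[C@H](O[Si](C)(C)C(C)(C)C)[C@@H](C)C=O | intermediate
24 | (R)-4-benzyl-3-propionyloxazolidin-2-one | CCC(=O)N1C(=O)OC[C@H]1Cc1ccccc1 | starting material
25 | Z(O)-dibutylboron enolate of 24 | C/C=C(\OB(CCCC)CCCC)N1C(=O)OC[C@H]1Cc1ccccc1 | intermediate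
26 | C15–C24 syn-aldol imide | C=C/C=C\[C@H](C)[C@H](O[Si](C)(C)C(C)(C)C)[C@@H](C)[C@H](O)[C@@H](C)C(=O)N1C(=O)OC[C@H]1Cc1ccccc1 | intermediate
27 | 17,19-bis-TBS imide | C=C/C=C\[C@H](C)[C@H](O[Si](C)(C)C(C)(C)C)[C@@H](C)[C@H](O[Si](C)(C)C(C)(C)C)[C@@H](C)C(=O)N1C(=O)OC[C@H]1Cc1ccccc1 | intermediate
28 | C15 alcohol | C=C/C=C\[C@H](C)[C@H](O[Si](C)(C)C(C)(C)C)[C@@H](C)[C@H](O[Si](C)(C)C(C)(C)C)[C@@H](C)CO | intermediate
29 | C15 iodide | C=C/C=C\[C@H](C)[C@H](O[Si](C)(C)C(C)(C)C)[C@@H](C)[C@H](O[Si](C)(C)C(C)(C)C)[C@@H](C)CI | intermediate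
30 | C15 alkyllithium | C=C/C=C\[C@H](C)[C@H](O[Si](C)(C)C(C)(C)C)[C@@H](C)[C@H](O[Si](C)(C)C(C)(C)C)[C@@H](C)C[Li] | intermediate
31 | lithium B-alkyl-B-methoxy-9-BBN borinate | C=C/C=C\[C@H](C)[C@H](O[Si](C)(C)C(C)(C)C)[C@@H](C)[C@H](O[Si](C)(C)C(C)(C)C)[C@@H](C)C[B-]1(OC)C2CCCC1CCC2.[Li+] | intermediate
32 | 3,11,17,19-tetra-TBS descarbamoyl-discodermolide | C=C/C=C\[C@H](C)[C@H](O[Si](C)(C)C(C)(C)C)[C@@H](C)[C@H](O[Si](C)(C)C(C)(C)C)[C@@H](C)C/C(C)=C\[C@H](C)[C@@H](O[Si](C)(C)C(C)(C)C)[C@@H](C)/C=C\[C@@H](O)C[C@@H]1OC(=O)[C@H](C)[C@@H](O[Si](C)(C)C(C)(C)C)[C@H]1C | intermediate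
33 | CNP0103248.1, (2R,3S,4R,5S,7S,10S,11S,12S,16S,17R,18S,19S,20S; 8Z,13Z,21Z) | C=C/C=C\[C@H](C)[C@H](O)[C@@H](C)[C@H](O)[C@@H](C)C/C(C)=C\[C@H](C)[C@@H](O)[C@@H](C)/C=C\[C@@H](O)C[C@@H]1OC(=O)[C@H](C)[C@@H](O)[C@H]1C | target

## Step count
- **Total:** 22 steps.
- **Longest linear sequence:** 13 steps from 3. Two equal lines exist: steps 2–5, 7–13, 21, 22, and steps 2–5, 14–22.

## Steps most likely to fail

**Step 9 (C5 selectivity).** The required product is anti‑Felkin and relies on remote induction. The fallback sets out from 10 (with 11 from step 7) and returns at 15.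
- C5 is fixed first under reagent control by Brown allylation of 10 with (−)‑Ipc2B‑allyl, giving the (5S)‑homoallylic alcohol F1.
- Ozonolysis gives the β‑hydroxy aldehyde F2.
- Addition of excess lithium acetylide 11 forms the C7–C8 bond instead of C5–C6, giving the propargylic diol F3. Its C7 epimers do not matter.
- MnO2 oxidises only the propargylic carbinol, giving the β‑hydroxy ynone F4.
- Lindlar semihydrogenation then gives 15.

**Step 12 (three oxidations next to a free allylic 7‑OH).** The fallback sets out from 15 and returns at 20. C7 is kept as the ketone during the oxidations and is set later by a different stereocontrol element.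
- HF·pyridine on 15 gives the keto triol F5.
- TEMPO/PhI(OAc)2 gives the lactone aldehyde enone F6.
- Zhao–Wittig olefination gives the vinyl iodide enone F7.
- K‑Selectride at −78 °C reduces the C7 ketone 1,2 under control of the adjacent lactone stereocentre, giving 20.

**Step 13 (Zhao–Wittig on a precious, unprotected substrate; typically moderate yield).** The fallback sets out from 19 and returns at 32.
- Dibromomethylenation with preformed Ph3P=CBr2 (from Ph3P+CHBr2 Br− and t‑BuOK, so no Appel‑active species meets the free OH) gives the 1,1‑dibromoalkene F8.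
- Pd(DPEphos)Cl2‑catalysed trans‑selective Negishi methylation with Me2Zn gives the (Z)‑2‑bromoalkene F9.
- F9 is coupled with borinate 31 using Pd(t‑Bu3P)2, with retention, giving 32.

## Further compounds
F1 | step 9 | (5S)-homoallylic alcohol from 10 | C=CC[C@H](O)[C@H](C)[C@H](O[Si](C)(C)C(C)(C)C)[C@@H](C)CO[Si](C)(C)C(C)(C)C
F2 | step 9 | C1–C7 β-hydroxy aldehyde | O=CC[C@H](O)[C@H](C)[C@H](O[Si](C)(C)C(C)(C)C)[C@@H](C)CO[Si](C)(C)C(C)(C)C
F3 | step 9 | C1–C13 propargylic 5,7-diol (C7 epimers) | CC(C)(C)[Si](C)(C)OC[C@H](C)[C@@H](O[Si](C)(C)C(C)(C)C)[C@@H](C)C#CC(O)C[C@H](O)[C@H](C)[C@H](O[Si](C)(C)C(C)(C)C)[C@@H](C)CO[Si](C)(C)C(C)(C)C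
F4 | step 9 | C1–C13 β-hydroxy ynone | CC(C)(C)[Si](C)(C)OC[C@H](C)[C@@H](O[Si](C)(C)C(C)(C)C)[C@@H](C)C#CC(=O)C[C@H](O)[C@H](C)[C@H](O[Si](C)(C)C(C)(C)C)[C@@H](C)CO[Si](C)(C)C(C)(C)C
F5 | step 12 | C1,C5,C13-triol 7-keto Z-enone | OC[C@H](C)[C@@H](O[Si](C)(C)C(C)(C)C)[C@@H](C)/C=C\C(=O)C[C@H](O)[C@H](C)[C@H](O[Si](C)(C)C(C)(C)C)[C@@H](C)CO
F6 | step 12 | lactone C13 aldehyde 7-keto Z-enone | O=C[C@H](C)[C@@H](O[Si](C)(C)C(C)(C)C)[C@@H](C)/C=C\C(=O)C[C@@H]1OC(=O)[C@H](C)[C@@H](O[Si](C)(C)C(C)(C)C)[C@H]1C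
F7 | step 12 | (Z)-vinyl iodide 7-keto Z-enone | I/C(C)=C\[C@H](C)[C@@H](O[Si](C)(C)C(C)(C)C)[C@@H](C)/C=C\C(=O)C[C@@H]1OC(=O)[C@H](C)[C@@H](O[Si](C)(C)C(C)(C)C)[C@H]1C
F8 | step 13 | C14 1,1-dibromoalkene | BrC(Br)=C[C@H](C)[C@@H](O[Si](C)(C)C(C)(C)C)[C@@H](C)/C=C\[C@@H](O)C[C@@H]1OC(=O)[C@H](C)[C@@H](O[Si](C)(C)C(C)(C)C)[C@H]1C
F9 | step 13 | C1–C14 (Z)-vinyl bromide | Br/C(C)=C\[C@H](C)[C@@H](O[Si](C)(C)C(C)(C)C)[C@@H](C)/C=C\[C@@H](O)C[C@@H]1OC(=O)[C@H](C)[C@@H](O[Si](C)(C)C(C)(C)C)[C@H]1C
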